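**Retrosynthetic overview**

1. Chromene numbering is used: ring A is the oxygenated benzene ring (C4a, C5–C8, C8a), ring B the pyran ring (O1, C2, C3, C4, C4a, C8a), ring C the 4-hydroxyphenyl ring.
2. Target 11 ⇐ silyl ether 10 ⇐ alkyne 8: ring B is opened at C3–C2 to give an acyclic isomer, an ortho-ethynyl aryl isopropyl ether. Forward, PtI4 should trigger a 1,5-hydride shift from the isopropyl C–H to C4, after which the alkenylplatinum carbon C3 closes onto the oxocarbenium carbon C2.
3. Enabling feature: C2 carries O1 and two methyl groups, so it can start as the hydridic methine C–H of an isopropyl ether (tertiary oxocarbenium after hydride loss). This C–H is held 1,5 to C4 through O1–C8a–C4a, and C4 and C3 start as the inner and outer carbons of a terminal alkyne on C4a.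
4. 8 ⇐ salicylaldehyde 6 (one-carbon homologation) ⇐ 3: the O1 isopropyl and O7 prenyl groups are told apart by the chelated ortho-hydroxyl versus the acidic para-hydroxyl of a 2,4-dihydroxybenzaldehyde. 3 ⇐ dihydroresveratrol 1 by formylation next to the side chain.
5. Ring order: rings A and C and the ethylene bridge are bought in 1; ring B is the only ring made, and it is made last but one (step 6).

Key step: step 6

Assumption: dihydroresveratrol 1 is taken as a purchasable compound; all other atoms come from bulk reagents.

**Route**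

Step 1
Reactants: 1 dihydroresveratrol
Product: 3 2,4-dihydroxy-6-[2-(4-hydroxyphenyl)ethyl]benzaldehyde, via aryl iminium chloride 2 (not isolated)
Conditions: POCl3 (1.3 equiv), DMF, 0 °C to rt; then H2O, 50 °C
Reagents that add atoms: N,N-dimethylformamide CN(C)C=O; water O
Why: Vilsmeier–Haack formylation, in which the resorcinol ring A is far more nucleophilic than ring C and should be attacked para to one hydroxyl and ortho to the other (next to the side chain, as with orcinol and olivetol) to give iminium 2, which is hydrolysed on aqueous work-up.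

Step 2
Reactants: 3 2,4-dihydroxy-6-[2-(4-hydroxyphenyl)ethyl]benzaldehyde
Product: 4 2-hydroxy-6-[2-(4-hydroxyphenyl)ethyl]-4-(3-methylbut-2-enyloxy)benzaldehyde
Conditions: prenyl bromide (1.05 equiv), CsHCO3 (1.5 equiv), MeCN, 60 °C
Reagents that add atoms: prenyl bromide CC(C)=CCBr
Why: Williamson etherification under bicarbonate control, in which only the hydroxyl para to the formyl group is acidic enough to be deprotonated, the ortho hydroxyl being locked in a hydrogen bond to the carbonyl and the ring-C phenol staying protonated, so that mono-O-prenylation at the future O7 is expected.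

Step 3
Reactants: 4 2-hydroxy-6-[2-(4-hydroxyphenyl)ethyl]-4-(3-methylbut-2-enyloxy)benzaldehyde
Product: 5 2-hydroxy-4-(3-methylbut-2-enyloxy)-6-[2-(4-triisopropylsilyloxyphenyl)ethyl]benzaldehyde
Conditions: iPr3SiCl (1.1 equiv), imidazole (2 equiv), DMF, 0 °C to rt
Reagents that add atoms: chlorotriisopropylsilane CC(C)[Si](Cl)(C(C)C)C(C)C
Why: Silyl ether formation at the free ring-C phenol, the chelated and hindered ortho-hydroxyl of the salicylaldehyde being expected not to react with the bulky chlorosilane under these mild conditions.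

Step 4
Reactants: 5 2-hydroxy-4-(3-methylbut-2-enyloxy)-6-[2-(4-triisopropylsilyloxyphenyl)ethyl]benzaldehyde
Product: 6 2-isopropoxy-4-(3-methylbut-2-enyloxy)-6-[2-(4-triisopropylsilyloxyphenyl)ethyl]benzaldehyde
Conditions: iPrOH (1.5 equiv), PPh3 (1.5 equiv), DIAD (1.5 equiv), THF, 0 °C to rt
Reagents that add atoms: propan-2-ol CC(C)O
Why: Mitsunobu etherification of the acidic salicylaldehyde hydroxyl with the activated secondary alcohol under neutral conditions, which should leave the aryl silyl ether, the aldehyde and the prenyl ether untouched.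

Step 5
Reactants: 6 2-isopropoxy-4-(3-methylbut-2-enyloxy)-6-[2-(4-triisopropylsilyloxyphenyl)ethyl]benzaldehyde
Product: 8 2-ethynyl-1-isopropoxy-5-(3-methylbut-2-enyloxy)-3-[2-(4-triisopropylsilyloxyphenyl)ethyl]benzene, via diazoalkene 7 (not isolated)
Conditions: Me3SiCHN2 (1.3 equiv), LiN(iPr)2 (1.3 equiv), THF, −78 °C; then 6, −78 °C to rt
Reagents that add atoms: trimethylsilyldiazomethane C[Si](C)(C)C=[N+]=[N-]
Why: Colvin-type one-carbon homologation, in which lithiated trimethylsilyldiazomethane adds to the non-enolisable aldehyde, Peterson-type loss of lithium trimethylsilanolate gives diazoalkene 7, and loss of N2 with 1,2-hydrogen shift gives the terminal alkyne without the methanolic base that could endanger the aryl silyl ether.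

Step 6
Reactants: 8 2-ethynyl-1-isopropoxy-5-(3-methylbut-2-enyloxy)-3-[2-(4-triisopropylsilyloxyphenyl)ethyl]benzene
Product: 10 2,2-dimethyl-7-(3-methylbut-2-enyloxy)-5-[2-(4-triisopropylsilyloxyphenyl)ethyl]-2H-chromene, via alkenylplatinate oxocarbenium zwitterion 9 (not isolated)
Conditions: PtI4 (10 mol %), 4 Å molecular sieves, MeCN (0.02 M), 80 °C, argon
Reagents that add atoms: none
Why: Proposed new method: PtI4 binds the terminal alkyne of 8 and slips towards the outer carbon C3, so that C4 becomes electrophilic; the methine hydrogen of the isopropyl ether, held over C4 through O1–C8a–C4a, is delivered as hydride (1,5-shift, six-membered transition state) to give zwitterion 9, a tertiary aryl oxocarbenium at C2 facing a Z-alkenylplatinate at C3, which collapses by C3–C2 bond formation with release of PtI4. The closest known reaction types are the PtI4-catalysed hydride-transfer alkenylation of ether alpha C–H bonds by tethered terminal alkynes and the Lewis-acid 1,5-hydride shift/cyclisation of ortho-vinylaryl alkyl ethers, which gives dihydrobenzopyrans by the same C2–C3 closure; new here is the pairing of an aryl isopropyl ether donor with an unactivated aryl alkyne acceptor, which should give the 2H-chromene at the correct oxidation level in a fully atom-economic isomerisation. Ring B closes in a 6-endo-trig mode: the alkenyl carbon C3 adds to C2 of the endocyclic C2=O1 oxocarbenium, and the C3=C4 bond also lies in the ring. No stereocentre is formed, since C2 carries two methyl groups and the C3=C4 double bond is necessarily cis within the ring (hydride and platinum add anti across the alkyne, so platinum ends cis to ring A). The selectivity needed is hydride transfer from the isopropyl C–H and not from the benzylic CH2 on C5, C–C and not O–C closure, and survival of the prenyl ether: the ether C–H is tertiary, assisted by the O1 lone pair and the only one placed 1,5 to C4 (the benzylic hydrogen would need a 1,4-shift or a vinylidene pathway), attack of O1 on C3 would require loss of the isopropyl group, and the prenyloxy group on C7 cannot reach the alkyne while donation from O7 (para to C4a) helps C4 accept the hydride.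

Step 7
Reactants: 10 2,2-dimethyl-7-(3-methylbut-2-enyloxy)-5-[2-(4-triisopropylsilyloxyphenyl)ethyl]-2H-chromene
Product: 11 4-[2-[2,2-dimethyl-7-(3-methylbut-2-enyloxy)-2H-chromen-5-yl]ethyl]phenol
Conditions: Bu4NF (1.1 equiv), AcOH (1.1 equiv), THF, 0 °C
Reagents that add atoms: none
Why: Fluoride-mediated cleavage of the aryl silyl ether, buffered with acetic acid so that the chromene and the prenyl ether are exposed to neither strong base nor strong acid.

**Compound list**

1 | dihydroresveratrol, 5-[2-(4-hydroxyphenyl)ethyl]benzene-1,3-diol | Oc1ccc(CCc2cc(O)cc(O)c2)cc1 | starting material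
2 | [2,4-dihydroxy-6-[2-(4-hydroxyphenyl)ethyl]benzylidene]dimethyliminium chloride | C[N+](C)=Cc1c(O)cc(O)cc1CCc1ccc(O)cc1.[Cl-] | intermediate
3 | 2,4-dihydroxy-6-[2-(4-hydroxyphenyl)ethyl]benzaldehyde | O=Cc1c(O)cc(O)cc1CCc1ccc(O)cc1 | intermediate
4 | 2-hydroxy-6-[2-(4-hydroxyphenyl)ethyl]-4-(3-methylbut-2-enyloxy)benzaldehyde | O=Cc1c(O)cc(OCC=C(C)C)cc1CCc1ccc(O)cc1 | intermediate
5 | 2-hydroxy-4-(3-methylbut-2-enyloxy)-6-[2-(4-triisopropylsilyloxyphenyl)ethyl]benzaldehyde | O=Cc1c(O)cc(OCC=C(C)C)cc1CCc1ccc(O[Si](C(C)C)(C(C)C)C(C)C)cc1 | intermediate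
6 | 2-isopropoxy-4-(3-methylbut-2-enyloxy)-6-[2-(4-triisopropylsilyloxyphenyl)ethyl]benzaldehyde | O=Cc1c(OC(C)C)cc(OCC=C(C)C)cc1CCc1ccc(O[Si](C(C)C)(C(C)C)C(C)C)cc1 | intermediate
7 | 2-(2-diazoethenyl)-1-isopropoxy-5-(3-methylbut-2-enyloxy)-3-[2-(4-triisopropylsilyloxyphenyl)ethyl]benzene | [N-]=[N+]=C=Cc1c(OC(C)C)cc(OCC=C(C)C)cc1CCc1ccc(O[Si](C(C)C)(C(C)C)C(C)C)cc1 | intermediate
8 | 2-ethynyl-1-isopropoxy-5-(3-methylbut-2-enyloxy)-3-[2-(4-triisopropylsilyloxyphenyl)ethyl]benzene | C#Cc1c(OC(C)C)cc(OCC=C(C)C)cc1CCc1ccc(O[Si](C(C)C)(C(C)C)C(C)C)cc1 | intermediate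
9 | zwitterion: propan-2-ylidene oxonium on O1 and Z-alkenyl tetraiodoplatinate on C4a, with the transferred hydrogen on C4 | CC(C)=[O+]c1cc(OCC=C(C)C)cc(CCc2ccc(O[Si](C(C)C)(C(C)C)C(C)C)cc2)c1/C=C\[Pt-](I)(I)(I)I | intermediate
10 | 2,2-dimethyl-7-(3-methylbut-2-enyloxy)-5-[2-(4-triisopropylsilyloxyphenyl)ethyl]-2H-chromene | CC(C)=CCOc1cc(CCc2ccc(O[Si](C(C)C)(C(C)C)C(C)C)cc2)c2c(c1)OC(C)(C)C=C2 | intermediate
11 | 4-[2-[2,2-dimethyl-7-(3-methylbut-2-enyloxy)-2H-chromen-5-yl]ethyl]phenol (CNP0337021.0) | CC(C)=CCOc1cc(CCc2ccc(O)cc2)c2c(c1)OC(C)(C)C=C2 | target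

**Summary**

Total step count: 7. Longest linear sequence: 7 steps (1 to 11). The target has no stereocentre; the only stereo-element, the cis C3=C4 bond, is fixed by ring B.

**Steps most likely to fail**

Step 6 (Proposed new method). Possible failure processes:
- hydride delivery from the benzylic CH2 on C5 through a platinum vinylidene, leading to indene-type cyclisation;
- attack of O1 on the activated alkyne with loss of propene, leading to benzofuran formation;
- hydration of the alkyne;
- ionisation of the prenyl ether by traces of acid.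

Fallback with known chemistry, setting out from 5 and returning at 10: addition of Me2C=CHMgBr (2.5 equiv, THF, 0 °C) to the salicylaldehyde should give the racemic allylic benzylic alcohol F1. Gentle warming in toluene with a trace of pyridinium tosylate should dehydrate it to the ortho-quinone methide F2, which closes by oxa-6π electrocyclisation to 10. Ring B is then closed at O1–C2, and compounds 6 to 9 are bypassed.

Step 2. Possible failure processes: alkylation of the ring-C phenol, double alkylation, or C-prenylation of ring A.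

Fallback, setting out from 3 and returning at 5: iPr3SiCl (2.2 equiv) and imidazole should give the bis(silyl ether) F3, with the chelated hydroxyl left free. The silyl group para to the formyl group sits on the much better leaving phenoxide and should be removed selectively with LiOAc in wet DMF, giving the mono(silyl ether) F4. Prenyl bromide with K2CO3 in acetone should then alkylate the non-chelated hydroxyl, the classical selectivity of 2,4-dihydroxybenzaldehydes, to give 5. Compound 4 is bypassed.

Step 5. Possible failure processes: slow addition of the bulky lithiated diazomethane to the doubly ortho-substituted, electron-rich aldehyde, or attack of the organolithium on the aryl silyl ether.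

Fallback, setting out from 6 and returning at 8: Corey–Fuchs sequence. CBr4 and PPh3 (CH2Cl2, 0 °C) should give the 1,1-dibromoalkene F5. n-BuLi (2.2 equiv, THF, −78 °C) should then give the lithium acetylide F6 by bromine–lithium exchange and Fritsch–Buttenberg–Wiechell rearrangement, and aqueous quench gives 8.

**Further compounds**

F1 | step 6 | racemic 2-(1-hydroxy-3-methylbut-2-enyl)-5-(3-methylbut-2-enyloxy)-3-[2-(4-triisopropylsilyloxyphenyl)ethyl]phenol | CC(C)=CC(O)c1c(O)cc(OCC=C(C)C)cc1CCc1ccc(O[Si](C(C)C)(C(C)C)C(C)C)cc1
F2 | step 6 | ortho-quinone methide, 6-(3-methylbut-2-enylidene)-3-(3-methylbut-2-enyloxy)-5-[2-(4-triisopropylsilyloxyphenyl)ethyl]cyclohexa-2,4-dienone, butenylidene chain cis to the carbonyl | CC(C)=C/C=C1\C(=O)C=C(OCC=C(C)C)C=C1CCc1ccc(O[Si](C(C)C)(C(C)C)C(C)C)cc1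
F3 | step 2 | 2-hydroxy-4-triisopropylsilyloxy-6-[2-(4-triisopropylsilyloxyphenyl)ethyl]benzaldehyde | O=Cc1c(O)cc(O[Si](C(C)C)(C(C)C)C(C)C)cc1CCc1ccc(O[Si](C(C)C)(C(C)C)C(C)C)cc1
F4 | step 2 | 2,4-dihydroxy-6-[2-(4-triisopropylsilyloxyphenyl)ethyl]benzaldehyde | O=Cc1c(O)cc(O)cc1CCc1ccc(O[Si](C(C)C)(C(C)C)C(C)C)cc1
F5 | step 5 | 2-(2,2-dibromoethenyl)-1-isopropoxy-5-(3-methylbut-2-enyloxy)-3-[2-(4-triisopropylsilyloxyphenyl)ethyl]benzene | BrC(Br)=Cc1c(OC(C)C)cc(OCC=C(C)C)cc1CCc1ccc(O[Si](C(C)C)(C(C)C)C(C)C)cc1
F6 | step 5 | lithium acetylide of 8 | [Li]C#Cc1c(OC(C)C)cc(OCC=C(C)C)cc1CCc1ccc(O[Si](C(C)C)(C(C)C)C(C)C)cc1
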